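The cyclobutane of the target (C6, C7, C3', C8'), fused to the cyclohexene ring and spiro at C3' to the phthalide lactone ring, is the seam of a crossed [2+2] dimer: it joins the C6=C7 bond of (Z)-ligustilide 1 to the exocyclic C3'=C8' enol-lactone bond of (Z)-3-butylidenephthalide 2, both commercial. One photocycloaddition builds the whole skeleton: excited 1 bonds through C6 to C8' of 2, and the doubly stabilised 1,4-biradical 3 (pentadienyl at C7, benzylic α-oxy at C3') closes the four-membered ring by C7–C3' recombination, fixing the relative configuration of all four stereocentres in racemate 4. Chromatography on a chiral phase then gives the (6S,7R,8'R,3'R) enantiomer 5.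

Key step: step 1

Assumption: 1 and 2 are bought as the pure Z isomers (1 freshly chromatographed and kept cold under argon); phthalide numbering is used throughout, with primes for the unit that comes from 2.

Step 1
Reactants: 1 (Z)-ligustilide; 2 (Z)-3-butylidenephthalide (8 equiv, excess recovered)
Product: 4 racemic 6.8',7.3'-linked cyclobutane heterodimer (rac-5), via triplet 1,4-biradical 3 (not isolated)
Conditions: hν (365 nm LEDs), degassed CH2Cl2 (0.02 M in 1), 0 °C; then SiO2 and C18 HPLC
Reagents that add atoms: none
Why: Crossed [2+2] photocycloaddition: light of 365 nm should be absorbed mainly by the cross-conjugated trienyl lactone of 1, whose excited state (triplet after intersystem crossing) bonds through its diene terminus C6 to C8' of ground-state 2 to give biradical 3, and after spin inversion C7–C3' recombination closes the cyclobutane, so this bond is the ring-closing event. The closest known reaction type is the light-induced [2+2] dimerisation of (Z)-ligustilide through the same two alkene types (endocyclic C6=C7 plus exocyclic C3=C8), run here as a crossed reaction. The four-membered ring closes by 1,4-biradical recombination (a 4-exo radical–radical coupling), which should be preferred over 1,6-closure at C3a because that would join two fully substituted carbons. C6 and C7 must become cis because a cyclobutane fused to the cyclohexene tolerates only a cis junction, while C8' and C3' follow from the stacking topology in which the planar benzo ring of 2 lies over the open H6/H7 side of the diene, so that closure faster than rotation about C8'–C3' keeps propyl cis to the lactone oxygen and places the benzo ring on the convex face; the product is racemic. The step needs crossed over homo-dimerisation, secured by the excess of 2 and selective excitation of dilute 1, and the 6.8',7.3' regiochemistry, secured by the stabilisation of both radical centres of 3; isomeric adducts and E isomers would be removed by chromatography, and the product, lacking the triene, should be transparent at 365 nm.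

Step 2
Reactants: 4 racemic 6.8',7.3'-linked cyclobutane heterodimer
Product: 5 (6S,7R,8'R,3'R) heterodimer, the target
Conditions: preparative HPLC on amylose tris(3,5-dimethylphenylcarbamate) phase, n-hexane/i-PrOH, 25 °C
Reagents that add atoms: none
Why: Enantiomer resolution by chromatography on a polysaccharide chiral stationary phase, a standard separation for rigid neutral lactones, makes or breaks no bond, so the relative configuration from step 1 is carried over and the (6S,7R,8'R,3'R) antipode is selected, its identity to be assigned by comparing its ECD curve with a TDDFT calculation or by anomalous-dispersion X-ray analysis.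

Compound list
1 | (Z)-ligustilide, (3Z)-3-butylidene-4,5-dihydro-2-benzofuran-1(3H)-one | CCC/C=C1\OC(=O)C2=C1CCC=C2 | starting material
2 | (Z)-3-butylidenephthalide, (3Z)-3-butylidene-2-benzofuran-1(3H)-one | CCC/C=C1\OC(=O)c2ccccc12 | starting material
3 | triplet 1,4-biradical with the C6–C8' bond formed, radical centres at C7 and C3' (racemic, both enantiomers written) | CCC/C=C1\OC(=O)C2=C1CC[C@H]([CH]2)[C@@H](CCC)[C]1OC(=O)c2ccccc12.CCC/C=C1\OC(=O)C2=C1CC[C@@H]([CH]2)[C@H](CCC)[C]1OC(=O)c2ccccc12 | intermediate
4 | racemic 6.8',7.3'-linked cyclobutane heterodimer: 1:1 mixture of 5 and its enantiomer (both written); H6, H7 and H8' on one cyclobutane face, propyl and lactone oxygen on the face of the cyclohexene ring, benzo ring on the opposite convex face, Z-butylidene retained | CCC/C=C1\OC(=O)C2=C1CC[C@H]1[C@@H](CCC)[C@@]3(OC(=O)c4ccccc43)[C@@H]21.CCC/C=C1\OC(=O)C2=C1CC[C@@H]1[C@H](CCC)[C@]3(OC(=O)c4ccccc43)[C@H]21 | intermediate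
5 | (6S,7R,8'R,3'R)-6.8',7.3'-linked [2+2] heterodimer of (Z)-ligustilide and (Z)-3-butylidenephthalide (spiro-phthalide at C3' on the cyclobutane, cis-fused to the (Z)-3-butylidene-tetrahydrophthalide) | CCC/C=C1\OC(=O)C2=C1CC[C@H]1[C@@H](CCC)[C@@]3(OC(=O)c4ccccc43)[C@@H]21 | target

Total step count: 2. Longest linear sequence: 2 steps (1 + 2 → 4 → 5).

Steps most likely to fail (the route has only two steps; both are ranked)

1. Step 1. Homodimerisation and thermal Diels–Alder dimerisation of 1, E/Z photoisomerisation of its butylidene group, or unselective closure of the biradical could outrun the crossed cycloaddition. Fallback, setting out from 1 and coming back at 4: 1 alone would be irradiated (365 nm, degassed CH2Cl2, concentrated solution), which removes the cross-selectivity problem. This should give the racemic 6.8',7.3' homodimer F1 of the same relative configuration (the riligustilide skeleton), whose spiro unit still carries a cyclohexa-1,3-diene ring. DDQ (1.1 equiv, toluene, 25 °C) should then aromatise only this ring to the benzo ring, since the other six-membered ring cannot aromatise without breaking the cyclobutane, and give 4.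

2. Step 2. The antipodes may be discriminated too weakly on the stationary phase at preparative loading, or their assignment may stay ambiguous. Fallback, setting out from 2 and coming back at 5, separating diastereomers instead of enantiomers:
- 2 would be irradiated (350 nm, degassed CH2Cl2, 0 °C) with commercial natural (S)-senkyunolide A, (3S)-3-butyl-4,5-dihydrophthalide. Its C3 stereocentre turns the two cyclobutane antipodes into diastereomers that silica should separate.
- The diastereomer F2 with the cyclobutane configuration of 5 would be carried on. Its known C3 centre also serves as internal reference for the assignment.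
- Et3N/TBSOTf (CH2Cl2, 0 °C) should erase C3 by forming the 2-silyloxyfuran F3.
- NBS (THF, −78 °C) should give the labile C3 bromide F4, and DBU added to the same flask should eliminate HBr towards C8 to give the thermodynamically preferred Z-butylidene lactone 5.

Further compounds
F1 | step 1 | racemic 6.8',7.3' [2+2] homodimer of 1, riligustilide skeleton with a 4',5'-dihydro spiro unit (both enantiomers written) | CCC/C=C1\OC(=O)C2=C1CC[C@H]1[C@@H](CCC)[C@@]3(OC(=O)C4=C3CCC=C4)[C@@H]21.CCC/C=C1\OC(=O)C2=C1CC[C@@H]1[C@H](CCC)[C@]3(OC(=O)C4=C3CCC=C4)[C@H]21
F2 | step 2 | (3S,6S,7R,8'R,3'R) cyclobutane adduct of (S)-senkyunolide A and 2 (3-butyl in place of 3-butylidene) | CCCC[C@@H]1OC(=O)C2=C1CC[C@H]1[C@@H](CCC)[C@@]3(OC(=O)c4ccccc43)[C@@H]21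
F3 | step 2 | 2-(tert-butyldimethylsilyloxy)furan derived from F2 (C3 now part of the furan) | CCCCc1oc(O[Si](C)(C)C(C)(C)C)c2c1CC[C@H]1[C@@H](CCC)[C@@]3(OC(=O)c4ccccc43)[C@@H]21
F4 | step 2 | 3-bromo-3-butyl butenolide derived from F3 (mixture of C3 epimers) | CCCCC1(Br)OC(=O)C2=C1CC[C@H]1[C@@H](CCC)[C@@]3(OC(=O)c4ccccc43)[C@@H]21
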